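**Plan**

- Working ring numbering: C1 ketone, C2 quaternary epoxide carbon carrying the chloroalkenyl arm, C3 epoxide CH, C4 CH2, C5 CHOAc, C6 CHMe.
- Retrosynthesis: the acetate and epoxide are removed first; the C2–CH= bond is cut (Suzuki–Miyaura) into a ring boronate and an (E)-2-chloro-3-iodoallyl amide; the amide C–N bond is cut into the lipid acid and an amine.
- The ring is cut at C1–C2 and C2–C3. C2 is a single carbon flanked by carbonyl carbon C1 and by C3, so it can enter as the carbon of dibromocarbene into a cyclopentanone silyl enol ether that already holds the cis C5–O/C6–Me pair; the bromine left on C2 is the handle for the arm.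
- Forward order: five-membered ketone, one-carbon enlargement to the six-membered 2-bromoenone, C1 reduction, borylation, coupling with the finished side chain, epoxide ring, reoxidation, silyl-to-acetate exchange.
- Stereochemistry: C5 from a CBS reduction, C6 from hydroboration anti to the C5 silyl ether, the temporary C1 carbinol from a second CBS reduction, C2/C3 from delivery of oxygen by that hydroxyl; lipid C7 (R) from an allylboration, the 4E alkene from a Johnson–Claisen rearrangement, the (E)-chloroalkene from anti iodochlorination of an alkyne followed by a stereoretentive coupling.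

Key step: step 6

Remark: the target is read as 7R in the lipid chain and E at the chloroalkene (chlorine trans to ring carbon C2); alkoxide and carboxylate salts that are only protonated on work-up are not numbered separately.

**Route**

Step 1
Reactants: 1 2-methylcyclopent-2-en-1-one
Product: 2 (1S)-2-methylcyclopent-2-en-1-ol
Conditions: (R)-2-methyl-CBS-oxazaborolidine (10 mol%), BH3·SMe2, THF, −20 °C; MeOH
Reagents that add atoms: none
Why: Corey–Bakshi–Shibata reduction in which the methyl-bearing alkene carbon acts as the large group, so the (R)-catalyst should deliver hydride to the face that gives the S carbinol, the future C5.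

Step 2
Reactants: 2 (1S)-2-methylcyclopent-2-en-1-ol
Product: 3 tert-butyldimethyl{[(1S)-2-methylcyclopent-2-en-1-yl]oxy}silane
Conditions: TBSCl, imidazole, DMF, 0 → 23 °C
Reagents that add atoms: tert-butyldimethylsilyl chloride, CC(C)(C)[Si](C)(C)Cl
Why: Imidazole-promoted silylation of a secondary allylic alcohol gives a bulky ether that steers the next step and tolerates the later base, carbene and hydride conditions.

Step 3
Reactants: 3 tert-butyldimethyl{[(1S)-2-methylcyclopent-2-en-1-yl]oxy}silane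
Product: 5 (1S,2R,3S)-3-[(tert-butyldimethylsilyl)oxy]-2-methylcyclopentan-1-ol, via alkylborane 4 (not isolated)
Conditions: BH3·THF, THF, 0 → 23 °C; NaOH, H2O2, 0 °C
Reagents that add atoms: hydrogen peroxide, OO
Why: Syn hydroboration places boron on the unsubstituted alkene carbon and hydrogen on the methyl-bearing carbon from the face opposite the silyl ether, so oxidation with retention should leave the methyl group cis to the silyloxy group (future C6) and the hydroxyl trans to the methyl group.

Step 4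
Reactants: 5 (1S,2R,3S)-3-[(tert-butyldimethylsilyl)oxy]-2-methylcyclopentan-1-ol
Product: 6 (2S,3S)-3-[(tert-butyldimethylsilyl)oxy]-2-methylcyclopentan-1-one
Conditions: Dess–Martin periodinane, NaHCO3, CH2Cl2, 0 → 23 °C
Reagents that add atoms: none
Why: Dess–Martin oxidation under buffered, non-basic conditions should give the ketone without epimerising the adjacent methyl-bearing centre or eliminating the β-silyloxy group.

Step 5
Reactants: 6 (2S,3S)-3-[(tert-butyldimethylsilyl)oxy]-2-methylcyclopentan-1-one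
Product: 8 (4S,5S)-4-[(tert-butyldimethylsilyl)oxy]-5-methyl-1-[(triethylsilyl)oxy]cyclopent-1-ene, via lithium enolate 7 (not isolated)
Conditions: LiN(iPr)2, THF, −78 °C; Et3SiCl, −78 → 0 °C
Reagents that add atoms: chlorotriethylsilane, CC[Si](Cl)(CC)CC
Why: Kinetic deprotonation by the hindered amide base takes a proton from the unsubstituted α-methylene and not from the methyl-bearing α-carbon, and O-silylation fixes the double bond on that side; triethylsilyl is chosen because it resists tert-butoxide and chromatography better than trimethylsilyl.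

Step 6
Reactants: 8 (4S,5S)-4-[(tert-butyldimethylsilyl)oxy]-5-methyl-1-[(triethylsilyl)oxy]cyclopent-1-ene; 9 bromoform
Product: 11 (5S,6S)-2-bromo-5-[(tert-butyldimethylsilyl)oxy]-6-methylcyclohex-2-en-1-one, via dibromocyclopropane 10 (not isolated)
Conditions: CHBr3, KOtBu, pentane, −30 → −10 °C; pH 7 buffer; then toluene, 23 → 60 °C; aq. NaHCO3
Reagents that add atoms: bromoform (compound 9), BrC(Br)Br
Why: α-Elimination of bromoform with KOtBu gives singlet dibromocarbene, which adds in a concerted [2+1] cheletropic way to the only electron-rich alkene of 8, the enol ether bond between future C1 and C3, so that the carbene carbon (future C2) forms its bonds to C1 and C3 and the three-membered ring of 10 closes on the face away from the C6 methyl group. The bromine that lies over the five-membered ring then ionises while the fusion bond C1–C3 breaks in a disrotatory two-electron electrocyclic opening pushed by the siloxy oxygen, so the six-membered ring arises by enlargement of the bicyclo[3.1.0]hexane and not by a cyclisation. Bromide takes the triethylsilyl group from the resulting 2-bromo-1-siloxyallyl cation and leaves the 2-bromoenone. The closest known reaction type is the dihalocarbene ring expansion of cyclic silyl enol ethers to 2-halocycloalk-2-enones. No lasting stereocentre is formed, since the two cyclopropane centres are destroyed in the opening and C5 and C6 are spectators. The step needs regioselectivity, which is fixed by the kinetic enolisation of step 5 away from the methyl-bearing carbon, and it needs the C6 centre next to the new ketone to escape enolisation, which the cold, non-polar carbene generation and the neutral thermal opening after removal of the base are meant to secure.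

Step 7
Reactants: 11 (5S,6S)-2-bromo-5-[(tert-butyldimethylsilyl)oxy]-6-methylcyclohex-2-en-1-one
Product: 12 (1S,5S,6R)-2-bromo-5-[(tert-butyldimethylsilyl)oxy]-6-methylcyclohex-2-en-1-ol
Conditions: (R)-2-methyl-CBS-oxazaborolidine (20 mol%), BH3·SMe2, THF, −40 °C; MeOH
Reagents that add atoms: none
Why: Corey–Bakshi–Shibata 1,2-reduction of an α-bromoenone with the bromoalkene carbon as the large group; the (R)-catalyst should deliver hydride to the face opposite the C6 methyl and C5 silyloxy groups (catalyst and substrate matched), placing the C1 hydroxyl cis to both.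

Step 8
Reactants: 12 (1S,5S,6R)-2-bromo-5-[(tert-butyldimethylsilyl)oxy]-6-methylcyclohex-2-en-1-ol
Product: 13 (1S,5S,6R)-5-[(tert-butyldimethylsilyl)oxy]-6-methyl-2-(4,4,5,5-tetramethyl-1,3,2-dioxaborolan-2-yl)cyclohex-2-en-1-ol
Conditions: B2pin2, PdCl2(dppf), KOAc, 1,4-dioxane, 80 °C
Reagents that add atoms: bis(pinacolato)diboron, CC1(C)OB(OC1(C)C)B1OC(C)(C)C(C)(C)O1
Why: Miyaura borylation of the alkenyl bromide; with the weak base KOAc the boronate should not couple further, and the free hydroxyl and the silyl ether are tolerated.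

Step 9
Reactants: 14 octanal
Product: 16 (4R)-undec-1-en-4-ol, via borinate ester 15 (not isolated)
Conditions: (−)-Ipc2B(allyl), Et2O, −78 °C; NaOH, H2O2, 0 → 23 °C
Reagents that add atoms: (−)-B-allyldiisopinocampheylborane, C=CCB([C@@H]1C[C@@H]2C[C@H]([C@H]1C)C2(C)C)[C@@H]1C[C@@H]2C[C@H]([C@H]1C)C2(C)C
Why: Brown allylboration through a chair six-membered transition state; the (−)-reagent (from (+)-α-pinene) adds allyl to the Si face of the aldehyde, which for a straight-chain aldehyde gives the R homoallylic alcohol, the future C7.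

Step 10
Reactants: 16 (4R)-undec-1-en-4-ol
Product: 17 (4R)-4-methoxyundec-1-ene
Conditions: NaH, MeI, THF, 0 → 23 °C
Reagents that add atoms: iodomethane, CI
Why: Williamson methylation of the sodium alkoxide, which does not touch the stereocentre.

Step 11
Reactants: 17 (4R)-4-methoxyundec-1-ene
Product: 19 (3R)-3-methoxydecanal, via ozonide 18 (not isolated)
Conditions: O3, CH2Cl2, −78 °C; PPh3, −78 → 23 °C
Reagents that add atoms: ozone, [O-][O+]=O
Why: Ozonolysis of the terminal alkene with reductive work-up removes one carbon and gives the β-methoxy aldehyde, which is used crude to avoid β-elimination.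

Step 12
Reactants: 19 (3R)-3-methoxydecanal
Product: 20 (5R)-5-methoxydodec-1-en-3-ol (both C3 epimers)
Conditions: CH2=CHMgBr, THF, −78 °C; aq. NH4Cl
Reagents that add atoms: vinylmagnesium bromide, C=C[Mg]Br
Why: Grignard 1,2-addition to the aldehyde at low temperature; the new carbinol centre forms as a mixture, which does not matter because it is destroyed in the next step.

Step 13
Reactants: 20 (5R)-5-methoxydodec-1-en-3-ol
Product: 22 ethyl (4E,7R)-7-methoxytetradec-4-enoate, via ketene acetal 21 (not isolated)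
Conditions: MeC(OEt)3, EtCO2H (cat.), 135 °C
Reagents that add atoms: triethyl orthoacetate, CCOC(C)(OCC)OCC
Why: Johnson–Claisen rearrangement through a chair transition state with the chain pseudo-equatorial, so both carbinol epimers should converge on the E alkene while two carbons are added and C7 is untouched.

Step 14
Reactants: 22 ethyl (4E,7R)-7-methoxytetradec-4-enoate
Product: 23 (4E,7R)-7-methoxytetradec-4-enoic acid
Conditions: LiOH, THF/MeOH/H2O, 23 °C; 1 M HCl
Reagents that add atoms: lithium hydroxide, [Li+].[OH-]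
Why: Saponification of the ethyl ester, to which the isolated alkene and the ether are inert.

Step 15
Reactants: 24 N-methylprop-2-yn-1-amine
Product: 25 2,2,2-trifluoro-N-methyl-N-(prop-2-yn-1-yl)acetamide
Conditions: (CF3CO)2O, Et3N, CH2Cl2, 0 °C
Reagents that add atoms: trifluoroacetic anhydride, O=C(OC(=O)C(F)(F)F)C(F)(F)F
Why: N-Acylation masks the amine against iodine monochloride with a carbonyl oxygen that is too weakly nucleophilic to trap an iodonium ion.

Step 16
Reactants: 25 2,2,2-trifluoro-N-methyl-N-(prop-2-yn-1-yl)acetamide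
Product: 26 N-[(2E)-2-chloro-3-iodoprop-2-en-1-yl]-2,2,2-trifluoro-N-methylacetamide
Conditions: ICl, CH2Cl2, −78 → 0 °C, dark
Reagents that add atoms: iodine monochloride, ClI
Why: Electrophilic anti addition of ICl to the terminal alkyne: iodine bridges and chloride opens the iodonium ion at the internal carbon from the opposite side, so iodine and chlorine should end up trans (E) with chlorine on the carbon next to CH2N.

Step 17
Reactants: 26 N-[(2E)-2-chloro-3-iodoprop-2-en-1-yl]-2,2,2-trifluoro-N-methylacetamide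
Product: 27 (2E)-2-chloro-3-iodo-N-methylprop-2-en-1-amine
Conditions: K2CO3, MeOH/H2O, 23 °C
Reagents that add atoms: none
Why: Mild basic solvolysis of the trifluoroacetamide frees the secondary amine, and alkenyl halides are inert to carbonate.

Step 18
Reactants: 23 (4E,7R)-7-methoxytetradec-4-enoic acid; 27 (2E)-2-chloro-3-iodo-N-methylprop-2-en-1-amine
Product: 29 (4E,7R)-N-[(2E)-2-chloro-3-iodoprop-2-en-1-yl]-7-methoxy-N-methyltetradec-4-enamide, via benzotriazolyl ester 28 (not isolated)
Conditions: EDC·HCl, HOBt, iPr2NEt, CH2Cl2, 0 → 23 °C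
Reagents that add atoms: none
Why: Carbodiimide/HOBt amide coupling of the acid with the secondary amine through the active ester.

Step 19
Reactants: 13 (1S,5S,6R)-5-[(tert-butyldimethylsilyl)oxy]-6-methyl-2-(4,4,5,5-tetramethyl-1,3,2-dioxaborolan-2-yl)cyclohex-2-en-1-ol; 29 (4E,7R)-N-[(2E)-2-chloro-3-iodoprop-2-en-1-yl]-7-methoxy-N-methyltetradec-4-enamide
Product: 30 (4E,7R)-N-[(2E)-3-{(4S,5R,6S)-4-[(tert-butyldimethylsilyl)oxy]-6-hydroxy-5-methylcyclohex-1-en-1-yl}-2-chloroprop-2-en-1-yl]-7-methoxy-N-methyltetradec-4-enamide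
Conditions: PdCl2(dppf), K3PO4, THF/H2O, 45 °C
Reagents that add atoms: none
Why: Suzuki–Miyaura coupling in which oxidative addition occurs at C–I far faster than at C–Cl and both partners keep their geometry, so ring carbon C2 replaces iodine trans to chlorine and the (E)-chlorodiene forms with the whole side chain in place.

Step 20
Reactants: 30 (4E,7R)-N-[(2E)-3-{(4S,5R,6S)-4-[(tert-butyldimethylsilyl)oxy]-6-hydroxy-5-methylcyclohex-1-en-1-yl}-2-chloroprop-2-en-1-yl]-7-methoxy-N-methyltetradec-4-enamide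
Product: 31 (4E,7R)-N-[(2E)-3-{(1S,2S,3R,4S,6R)-4-[(tert-butyldimethylsilyl)oxy]-2-hydroxy-3-methyl-7-oxabicyclo[4.1.0]heptan-1-yl}-2-chloroprop-2-en-1-yl]-7-methoxy-N-methyltetradec-4-enamide
Conditions: VO(acac)2 (5 mol%), t-BuOOH, CH2Cl2, 0 → 23 °C
Reagents that add atoms: tert-butyl hydroperoxide, CC(C)(C)OO
Why: Hydroxyl-directed epoxidation in which the vanadium alkoxide of the C1 allylic alcohol delivers oxygen to the ring alkene on the face of the hydroxyl, setting C2 and C3 with the epoxide cis to the C5 and C6 substituents, while the isolated E alkene and the electron-poor chloroalkene, which have no allylic hydroxyl, should stay untouched.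

Step 21
Reactants: 31 (4E,7R)-N-[(2E)-3-{(1S,2S,3R,4S,6R)-4-[(tert-butyldimethylsilyl)oxy]-2-hydroxy-3-methyl-7-oxabicyclo[4.1.0]heptan-1-yl}-2-chloroprop-2-en-1-yl]-7-methoxy-N-methyltetradec-4-enamide
Product: 32 (4E,7R)-N-[(2E)-3-{(1R,3S,4S,6R)-4-[(tert-butyldimethylsilyl)oxy]-3-methyl-2-oxo-7-oxabicyclo[4.1.0]heptan-1-yl}-2-chloroprop-2-en-1-yl]-7-methoxy-N-methyltetradec-4-enamide
Conditions: Dess–Martin periodinane, NaHCO3, CH2Cl2, 0 °C
Reagents that add atoms: none
Why: Dess–Martin oxidation of the epoxy alcohol restores the C1 ketone under buffered conditions that should leave the epoxide and the C6 centre alone.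

Step 22
Reactants: 32 (4E,7R)-N-[(2E)-3-{(1R,3S,4S,6R)-4-[(tert-butyldimethylsilyl)oxy]-3-methyl-2-oxo-7-oxabicyclo[4.1.0]heptan-1-yl}-2-chloroprop-2-en-1-yl]-7-methoxy-N-methyltetradec-4-enamide
Product: 33 (4E,7R)-N-[(2E)-2-chloro-3-{(1R,3S,4S,6R)-4-hydroxy-3-methyl-2-oxo-7-oxabicyclo[4.1.0]heptan-1-yl}prop-2-en-1-yl]-7-methoxy-N-methyltetradec-4-enamide
Conditions: HF·pyridine, pyridine, THF, 0 → 23 °C
Reagents that add atoms: none
Why: Fluoride cleavage of the secondary silyl ether under buffered, weakly acidic conditions, chosen over basic fluoride to avoid retro-aldol cleavage or β-elimination of the β-hydroxy ketone.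

Step 23
Reactants: 33 (4E,7R)-N-[(2E)-2-chloro-3-{(1R,3S,4S,6R)-4-hydroxy-3-methyl-2-oxo-7-oxabicyclo[4.1.0]heptan-1-yl}prop-2-en-1-yl]-7-methoxy-N-methyltetradec-4-enamide
Product: 34 (1R,3S,4S,6R)-1-[(1E)-2-chloro-3-{methyl[(4E,7R)-7-methoxytetradec-4-enoyl]amino}prop-1-en-1-yl]-3-methyl-2-oxo-7-oxabicyclo[4.1.0]heptan-4-yl acetate
Conditions: Ac2O, pyridine, DMAP (cat.), CH2Cl2, 0 °C
Reagents that add atoms: acetic anhydride, CC(=O)OC(C)=O
Why: DMAP-catalysed acyl transfer acetylates the secondary alcohol at low temperature and short reaction time, which should avoid elimination of the β-acetoxy ketone.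

**Compound list**

1 | 2-methylcyclopent-2-en-1-one | CC1=CCCC1=O | starting material
2 | (1S)-2-methylcyclopent-2-en-1-ol | CC1=CCC[C@@H]1O | intermediate
3 | tert-butyldimethyl{[(1S)-2-methylcyclopent-2-en-1-yl]oxy}silane | CC1=CCC[C@@H]1O[Si](C)(C)C(C)(C)C | intermediate
4 | [(1S,2R,3S)-3-{[tert-butyl(dimethyl)silyl]oxy}-2-methylcyclopentyl]borane (drawn as the monoalkylborane) | B[C@H]1CC[C@H](O[Si](C)(C)C(C)(C)C)[C@@H]1C | intermediate (not isolated)
5 | (1S,2R,3S)-3-[(tert-butyldimethylsilyl)oxy]-2-methylcyclopentan-1-ol | O[C@H]1CC[C@H](O[Si](C)(C)C(C)(C)C)[C@@H]1C | intermediate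
6 | (2S,3S)-3-[(tert-butyldimethylsilyl)oxy]-2-methylcyclopentan-1-one | O=C1CC[C@H](O[Si](C)(C)C(C)(C)C)[C@@H]1C | intermediate
7 | lithium (4S,5S)-4-[(tert-butyldimethylsilyl)oxy]-5-methylcyclopent-1-en-1-olate | [Li+].[O-]C1=CC[C@H](O[Si](C)(C)C(C)(C)C)[C@@H]1C | intermediate (not isolated)
8 | (4S,5S)-4-[(tert-butyldimethylsilyl)oxy]-5-methyl-1-[(triethylsilyl)oxy]cyclopent-1-ene | CC[Si](CC)(CC)OC1=CC[C@H](O[Si](C)(C)C(C)(C)C)[C@@H]1C | intermediate
9 | bromoform | BrC(Br)Br | starting material
10 | (1S,2S,3S,5S)-6,6-dibromo-3-[(tert-butyldimethylsilyl)oxy]-2-methyl-1-[(triethylsilyl)oxy]bicyclo[3.1.0]hexane (cyclopropane anti to the methyl group) | CC[Si](CC)(CC)O[C@@]12[C@@H](C)[C@@H](O[Si](C)(C)C(C)(C)C)C[C@@H]1C2(Br)Br | intermediate (not isolated)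
11 | (5S,6S)-2-bromo-5-[(tert-butyldimethylsilyl)oxy]-6-methylcyclohex-2-en-1-one | O=C1C(Br)=CC[C@H](O[Si](C)(C)C(C)(C)C)[C@@H]1C | intermediate
12 | (1S,5S,6R)-2-bromo-5-[(tert-butyldimethylsilyl)oxy]-6-methylcyclohex-2-en-1-ol | O[C@@H]1C(Br)=CC[C@H](O[Si](C)(C)C(C)(C)C)[C@@H]1C | intermediate
13 | (1S,5S,6R)-5-[(tert-butyldimethylsilyl)oxy]-6-methyl-2-(4,4,5,5-tetramethyl-1,3,2-dioxaborolan-2-yl)cyclohex-2-en-1-ol | O[C@@H]1C(B2OC(C)(C)C(C)(C)O2)=CC[C@H](O[Si](C)(C)C(C)(C)C)[C@@H]1C | intermediate
14 | octanal | CCCCCCCC=O | starting material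
15 | (4R)-undec-1-en-4-yl diisopinocampheylborinate (isopinocampheyl groups from (+)-α-pinene) | CCCCCCC[C@H](CC=C)OB([C@@H]1C[C@@H]2C[C@H]([C@H]1C)C2(C)C)[C@@H]1C[C@@H]2C[C@H]([C@H]1C)C2(C)C | intermediate (not isolated)
16 | (4R)-undec-1-en-4-ol | CCCCCCC[C@H](CC=C)O | intermediate
17 | (4R)-4-methoxyundec-1-ene | CCCCCCC[C@H](CC=C)OC | intermediate
18 | 3-[(2R)-2-methoxynonyl]-1,2,4-trioxolane (both ring epimers) | CCCCCCC[C@H](CC1OCOO1)OC | intermediate (not isolated)
19 | (3R)-3-methoxydecanal | CCCCCCC[C@H](CC=O)OC | intermediate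
20 | (5R)-5-methoxydodec-1-en-3-ol (both C3 epimers) | CCCCCCC[C@H](CC(O)C=C)OC | intermediate
21 | (5R)-3-[(1-ethoxyethenyl)oxy]-5-methoxydodec-1-ene | CCCCCCC[C@H](CC(OC(=C)OCC)C=C)OC | intermediate (not isolated)
22 | ethyl (4E,7R)-7-methoxytetradec-4-enoate | CCCCCCC[C@H](C/C=C/CCC(=O)OCC)OC | intermediate
23 | (4E,7R)-7-methoxytetradec-4-enoic acid | CCCCCCC[C@H](C/C=C/CCC(=O)O)OC | intermediate
24 | N-methylprop-2-yn-1-amine | CNCC#C | starting material
25 | 2,2,2-trifluoro-N-methyl-N-(prop-2-yn-1-yl)acetamide | CN(CC#C)C(=O)C(F)(F)F | intermediate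
26 | N-[(2E)-2-chloro-3-iodoprop-2-en-1-yl]-2,2,2-trifluoro-N-methylacetamide | CN(C/C(Cl)=C\I)C(=O)C(F)(F)F | intermediate
27 | (2E)-2-chloro-3-iodo-N-methylprop-2-en-1-amine | CNC/C(Cl)=C\I | intermediate
28 | 1H-benzotriazol-1-yl (4E,7R)-7-methoxytetradec-4-enoate | CCCCCCC[C@H](C/C=C/CCC(=O)On1nnc2ccccc12)OC | intermediate (not isolated)
29 | (4E,7R)-N-[(2E)-2-chloro-3-iodoprop-2-en-1-yl]-7-methoxy-N-methyltetradec-4-enamide | CCCCCCC[C@H](C/C=C/CCC(=O)N(C)C/C(Cl)=C\I)OC | intermediate
30 | (4E,7R)-N-[(2E)-3-{(4S,5R,6S)-4-[(tert-butyldimethylsilyl)oxy]-6-hydroxy-5-methylcyclohex-1-en-1-yl}-2-chloroprop-2-en-1-yl]-7-methoxy-N-methyltetradec-4-enamide | CCCCCCC[C@H](C/C=C/CCC(=O)N(C)C/C(Cl)=C\C1=CC[C@H](O[Si](C)(C)C(C)(C)C)[C@H](C)[C@@H]1O)OC | intermediate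
31 | (4E,7R)-N-[(2E)-3-{(1S,2S,3R,4S,6R)-4-[(tert-butyldimethylsilyl)oxy]-2-hydroxy-3-methyl-7-oxabicyclo[4.1.0]heptan-1-yl}-2-chloroprop-2-en-1-yl]-7-methoxy-N-methyltetradec-4-enamide | CCCCCCC[C@H](C/C=C/CCC(=O)N(C)C/C(Cl)=C\[C@@]12O[C@@H]1C[C@H](O[Si](C)(C)C(C)(C)C)[C@H](C)[C@@H]2O)OC | intermediate
32 | (4E,7R)-N-[(2E)-3-{(1R,3S,4S,6R)-4-[(tert-butyldimethylsilyl)oxy]-3-methyl-2-oxo-7-oxabicyclo[4.1.0]heptan-1-yl}-2-chloroprop-2-en-1-yl]-7-methoxy-N-methyltetradec-4-enamide | CCCCCCC[C@H](C/C=C/CCC(=O)N(C)C/C(Cl)=C\[C@@]12O[C@@H]1C[C@H](O[Si](C)(C)C(C)(C)C)[C@H](C)C2=O)OC | intermediate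
33 | (4E,7R)-N-[(2E)-2-chloro-3-{(1R,3S,4S,6R)-4-hydroxy-3-methyl-2-oxo-7-oxabicyclo[4.1.0]heptan-1-yl}prop-2-en-1-yl]-7-methoxy-N-methyltetradec-4-enamide | CCCCCCC[C@H](C/C=C/CCC(=O)N(C)C/C(Cl)=C\[C@@]12O[C@@H]1C[C@H](O)[C@H](C)C2=O)OC | intermediate
34 | (1R,3S,4S,6R)-1-[(1E)-2-chloro-3-{methyl[(4E,7R)-7-methoxytetradec-4-enoyl]amino}prop-1-en-1-yl]-3-methyl-2-oxo-7-oxabicyclo[4.1.0]heptan-4-yl acetate | CCCCCCC[C@H](C/C=C/CCC(=O)N(C)C/C(Cl)=C\[C@@]12O[C@@H]1C[C@H](OC(C)=O)[C@H](C)C2=O)OC | target

**Step count**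

Total: 23 steps. Longest linear sequence: 13 steps (steps 1–8 and 19–23, from 1).

**Steps most likely to fail**

1. Step 6. Under the basic carbene-generating conditions the new enone may enolise toward C6, which would scramble the C6 configuration and open the way to β-elimination of the silyl ether and aromatisation; tert-butoxide may also strip the enol silyl group before the carbene arrives. The fallback sets out from 8 and comes back at 11. It is a base-free one-carbon enlargement with the halogen put in afterwards. Cyclopropanation of 8 with Et2Zn and CH2I2 (Simmons–Smith, CH2Cl2, 0 °C) should give 3-[(tert-butyldimethylsilyl)oxy]-2-methyl-1-[(triethylsilyl)oxy]bicyclo[3.1.0]hexane F1. Oxidative opening of the fusion bond with FeCl3 in DMF should give the ring-enlarged (5S,6S)-5-[(tert-butyldimethylsilyl)oxy]-3-chloro-6-methylcyclohexan-1-one F2. Elimination with NaOAc in MeOH should give (5S,6S)-5-[(tert-butyldimethylsilyl)oxy]-6-methylcyclohex-2-en-1-one F3, and bromination–dehydrobromination (Br2, CH2Cl2, 0 °C; Et3N) returns 11.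

2. Step 16. Chloride may open the iodonium ion at the terminal carbon, or the amide oxygen may capture it, so that the addition gives the wrong regioisomer or a cyclised by-product. The fallback sets out from 23, 24 and 12 and comes back at 30. It carries the arm in as an alkyne and adds H and Cl syn afterwards. EDC/HOBt coupling of 23 with 24 should give (4E,7R)-7-methoxy-N-methyl-N-(prop-2-yn-1-yl)tetradec-4-enamide F4. Sonogashira coupling of F4 with 12 (PdCl2(PPh3)2, CuI, iPr2NH, THF, 50 °C) should give the ring enyne (the alkyne analogue of 30) F5. Copper-catalysed syn borylcupration–protonation (CuCl, PCy3, NaOtBu, B2pin2, MeOH, toluene) is expected to place boron on the alkyne carbon next to CH2N, since the propargylic nitrogen and the conjugating ring alkene direct the same way, giving the (Z)-alkenylboronate (30 with Bpin in place of Cl) F6. Chlorodeboronation with retention (CuCl2, MeOH/H2O, 60 °C) returns 30.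

3. Step 20. The face to which the C1 hydroxyl directs also carries the C5 silyl ether and the C6 methyl group, so oxygen transfer may be slow and the catalyst may instead oxidise the allylic alcohol to the dienone. The fallback sets out from 30 and comes back at 34. Desilylation first (Bu4NF, THF) should give the diene diol (30 with free C5 hydroxyl) F7. Both cis hydroxyls, allylic at C1 and homoallylic at C5, can then deliver the oxidant (VO(acac)2, t-BuOOH) to give the epoxy diol F8. Selective acetylation of the less hindered C5 hydroxyl (Ac2O, 2,4,6-collidine, CH2Cl2, −20 °C) should give the C5 acetate with free C1 hydroxyl F9, and Dess–Martin oxidation of the C1 carbinol gives 34. This order also avoids acetylating a β-hydroxy ketone.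

Further compounds
F1 | step 6 | 3-[(tert-butyldimethylsilyl)oxy]-2-methyl-1-[(triethylsilyl)oxy]bicyclo[3.1.0]hexane (cyclopropane anti to the methyl group) | CC[Si](CC)(CC)O[C@@]12[C@@H](C)[C@@H](O[Si](C)(C)C(C)(C)C)C[C@@H]1C2
F2 | step 6 | (5S,6S)-5-[(tert-butyldimethylsilyl)oxy]-3-chloro-6-methylcyclohexan-1-one (both C3 epimers) | O=C1CC(Cl)C[C@H](O[Si](C)(C)C(C)(C)C)[C@@H]1C
F3 | step 6 | (5S,6S)-5-[(tert-butyldimethylsilyl)oxy]-6-methylcyclohex-2-en-1-one | O=C1C=CC[C@H](O[Si](C)(C)C(C)(C)C)[C@@H]1C
F4 | step 16 | (4E,7R)-7-methoxy-N-methyl-N-(prop-2-yn-1-yl)tetradec-4-enamide | CCCCCCC[C@H](C/C=C/CCC(=O)N(C)CC#C)OC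
F5 | step 16 | (4E,7R)-N-(3-{(4S,5R,6S)-4-[(tert-butyldimethylsilyl)oxy]-6-hydroxy-5-methylcyclohex-1-en-1-yl}prop-2-yn-1-yl)-7-methoxy-N-methyltetradec-4-enamide | CCCCCCC[C@H](C/C=C/CCC(=O)N(C)CC#CC1=CC[C@H](O[Si](C)(C)C(C)(C)C)[C@H](C)[C@@H]1O)OC
F6 | step 16 | (4E,7R)-N-[(2Z)-3-{(4S,5R,6S)-4-[(tert-butyldimethylsilyl)oxy]-6-hydroxy-5-methylcyclohex-1-en-1-yl}-2-(4,4,5,5-tetramethyl-1,3,2-dioxaborolan-2-yl)prop-2-en-1-yl]-7-methoxy-N-methyltetradec-4-enamide | CCCCCCC[C@H](C/C=C/CCC(=O)N(C)C/C(B1OC(C)(C)C(C)(C)O1)=C\C1=CC[C@H](O[Si](C)(C)C(C)(C)C)[C@H](C)[C@@H]1O)OC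
F7 | step 20 | (4E,7R)-N-[(2E)-2-chloro-3-{(4S,5S,6S)-4,6-dihydroxy-5-methylcyclohex-1-en-1-yl}prop-2-en-1-yl]-7-methoxy-N-methyltetradec-4-enamide | CCCCCCC[C@H](C/C=C/CCC(=O)N(C)C/C(Cl)=C\C1=CC[C@H](O)[C@H](C)[C@@H]1O)OC
F8 | step 20 | epoxy diol: 31 with a free hydroxyl in place of the silyl ether | CCCCCCC[C@H](C/C=C/CCC(=O)N(C)C/C(Cl)=C\[C@@]12O[C@@H]1C[C@H](O)[C@H](C)[C@@H]2O)OC
F9 | step 20 | C1 carbinol of the target: 34 with a hydroxyl (cis to the epoxide) in place of the ketone | CCCCCCC[C@H](C/C=C/CCC(=O)N(C)C/C(Cl)=C\[C@@]12O[C@@H]1C[C@H](OC(C)=O)[C@H](C)[C@@H]2O)OC
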